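All runs were computed from invented constants; noise was put on by code.

**Ratio at stake.** In the beta run, the ratio of X charged to X left at 8.00 min is 3.41, from a single reading with a scatter of 1 percentage point. It gives 0.472 as the decay per equivalent s, the logarithm of that ratio over the equivalents of E charged. With X at 0.50 M and the time at 8.0 min held, s stays constant if the rate is first order in X, first order in E, and E follows one curve, in percent of its own charge, at every loading. The part of X left is then exp(−s × equivalents). Beta, with its one loading, cannot show how s moves with the equivalents, so s is a working assumption.

| flask | X | E | remark | time |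
|---|---|---|---|---|
| beta | 0.50 M | 2.6 equiv | run made earlier |  |
| summer | 0.50 M | 2.00 equiv |  | 8.0 min |
| dusk | 0.50 M | 3.00 equiv |  | 8.0 min |
| dawn | 0.50 M | 4.50 equiv |  | 8.0 min |

beta run (percent of the X charged)

| time / min | X / % | Q / % |
|---|---|---|
| 0.667 | 75.0 | 24.3 |
| 1.00 | 70.8 | 29.8 |
| 1.33 | 65.2 | 36.7 |
| 2.50 | 53.2 | 49.3 |
| 3.00 | 47.9 | 50.4 |
| 5.00 | 37.3 | 62.7 |
| 8.00 | 29.3 | 72.3 |

(readings scatter by 1 percentage point)



- part of the X that has reacted at the end, summer
- part of the X that has reacted at the end, dusk
- part of the X that has reacted at the end, dawn
- what raising the equivalents of E from its lowest to its highest value here does to the part of the X that has reacted (changes below 5 percentage points count as none) (it rises / it falls / no change)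

**What to charge.** X, the limiting reagent of these charges, stays as in beta, and so does the time, so that the beta reading carries over. E alone moves. This text's own reckoning with s gives 61.1% reacted in summer, 75.7% in dusk and 88.1% in dawn. That span of 27 points is more than the 5 points that counts as a change, so the three loadings are worth charging, and X left at the end is the reading to watch.

**The forecast.** The forecast gives 63%, 74% and 83%, with the trend "it rises", and it warns: “Both assume first order in E, which one loading cannot prove”. The two part most at dawn, where the reckoning above stands higher.

**The flasks.** Summer gives 61.1%, dusk 78.5% and dawn 92.3%; the trend is "it rises", by 31 points. Read back from these results, s is 0.472 in summer and 0.570 in dawn, so dawn lies 4.2 points above the reckoning.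

    X + E → G + Q (k = 0.00640 M⁻¹ s⁻¹)
    E + G ⇌ J, settled at all times (K = 240 M⁻¹)
    E ⇌ L (K = 1.10, k = 0.00740 s⁻¹)
    G → Z (k = 0.00490 s⁻¹)

**Neighbour flask.** The neighbour is dusk recharged with 1.80 equiv of E, less than beta held. The same s gives 57.2% reacted, and the flask gives 56.6%, with 43% of its charged X still there, unbound.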